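**Compound numbers used throughout:** 1 methyl eugenol; 2 (E)-methylisoeugenol; 3 radical cation of 2; 4 open-chain distonic radical cation (C2–C3 bond made); 5 aryltetralinyl radical (ring B closed); 6 target. Target numbering: ring A = benzo ring (C4a, C5–C8, C8a), ring B = carbocycle (C1–C4, C4a, C8a), ring C = pendant 3,4-dimethoxyphenyl on C1.

## Analysis of the target

Target 6 is a cyclolignan of the 1-aryl-1,2-dihydronaphthalene type. Ring A (methoxy groups on C6 and C7) is fused to ring B, which carries ring C on C1, methyl groups on C2 and C3, and the only alkene, C3=C4, conjugated with ring A. The two stereocentres are adjacent: C1 (R, a doubly benzylic methine) and C2 (S, an allylic methine), with ring C and the C2 methyl group trans. The constitution is that of two identical 3,4-dimethoxyphenyl–C3 units. Unit A is ring A with C4, C3 and the C3 methyl; unit B is ring C with C1, C2 and the C2 methyl. They are joined by the C2–C3 bond and the C1–C8a bond, C8a lies para to the C6 methoxy group, and the formula equals two molecules of 2 minus H2. The C1–H and C2–H bonds flank the styrene, so acid, base or oxidants can shift the alkene to C1=C2 or aromatise ring B; either event erases both stereocentres. Apart from four aryl methyl ethers there is no functional group, hence no anchor for an auxiliary, a directing group or a salt resolution. The difficulty is control rather than size: the absolute configuration of the trans C1/C2 pair must be set on a hydrocarbon framework, and the alkene placed at C3=C4 only, without over-oxidation.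

## Retrosynthetic reasoning

**6 ⇒ 5 (C3–H).** The C3=C4 double bond is traced back to loss of one hydrogen atom from C3 of the benzylic C4 radical 5. C3–H is the only C–H bond β to that radical that is not on an aromatic carbon, so the alkene position is dictated by the intermediate. The forward step is hydrogen-atom abstraction by a cobalt(II) co-catalyst, which also removes the redox equivalents as H2.

**5 ⇒ 4 (C1–C8a).** The C1–C8a bond is cut as an intramolecular Friedel–Crafts alkylation of ring A by a benzylic cation at C1. This is the place to cut because C8a is para to the C6 methoxy group and because the closure transiently dearomatises ring A (arenium ion), which is what turns unit A into a four-carbon "vinylarene diene". The forward reaction has to set C1 trans to the C2 methyl; a chair-like six-membered transition state with pseudo-equatorial substituents should do so.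

**4 ⇒ 3 + 2 (C2–C3).** The C2–C3 bond is the bond between the two β-carbons of the two propenyl units. Cutting it halves the molecule into two identical C11 pieces at the oxidation level of one radical cation 3 and one neutral alkene 2. The forward reaction has to set C2 in the absolute sense; this is assigned to a chiral counteranion that is ion-paired with 3 during C–C bond formation. The like-configured intermediate 4 is C2-symmetric, so it does not matter which terminus later becomes C1.

**3 ⇒ 2 (one electron).** Radical cation 3 is 2 minus one electron, supplied by photoinduced electron transfer to an excited acridinium whose only counterion is the chiral anion.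

**2 ⇒ 1 (alkene position).** The (E)-propenyl group of 2 is traced back to the allyl group of 1, a bulk commodity that is sold isomerically pure. The forward reaction is a catalytic one-position alkene isomerisation with E control.

## Alternatives that were turned down

**Alternative 1:** the textbook disconnection, C1–C8a by a cationic Friedel–Crafts cyclisation of a preformed, stereodefined chain. The forward sequence would build (2R,3R)-diketone A1 by auxiliary-controlled enolate chemistry and aryl ketone formation, and reduce it to diol A2. Acid would then ionise one benzylic alcohol, close ring B and dehydrate the C4 carbinol to 6. It was turned down on step economy and logic. A1 alone needs about five steps with a stoichiometric auxiliary. The chain carries four stereocentres, of which two (C3, C4) are thrown away. A2 can also close to the 2,5-diaryltetrahydrofuran under the same acid. The acid needed for dehydration is the reagent most likely to shift the alkene of 6 to C1=C2. Overall about seven to eight steps would lead to a 22-carbon hydrocarbon ether that is a plain dimer.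

**Alternative 2:** a dearomatisation, cutting the C1–ring C bond. Ligand-controlled conjugate addition of 3,4-dimethoxyphenyllithium to the hindered naphthoate A3 would give, after protonation, the trans ester A4. The carboxyl group would then be taken down to the C2 methyl. It was turned down because the precursor is not simpler than the target. A3 already contains rings A and B and needs four to five steps itself. The C2 substituent arrives at the carboxyl level and costs three more steps (reduction, sulfonylation, hydride displacement). These steps run through intermediates in which C2–H is α to a carbonyl and doubly activated, so epimerisation and aromatisation threaten. The total would be nine or more steps.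

**Alternative 3:** a photochemical closure of C1–C8a. Irradiation of diene A5 would cause conrotatory 6π-electrocyclisation through ring A to an 8a-H dihydronaphthalene. A thermal suprafacial [1,5]-hydrogen shift from C8a to C2 would then restore ring A and give the trans-1,2 pattern with the C3=C4 alkene. It was turned down because A5 is achiral and has no group that could hold a chiral sensitiser or auxiliary, so the product would be racemic. The reactive E,Z isomer would also have to be drawn from a photostationary mixture, and the dearomatised intermediate is easily intercepted by oxidants to give the arylnaphthalene. Making this route enantioselective would require carboxyl anchors in place of the methyl groups, which returns the step count of Alternative 2.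

Key step: step 2

Assumption: 1 is taken as the starting material because it is sold as a single isomer, whereas commercial methylisoeugenol is an E/Z mixture.

Assumption: which enantiomer of the chiral anion leads to (1R,2S)-6 cannot be deduced on paper; it is identified from the first run, and the route is written for that enantiomer.

## Route

Step 1
Reactants: 1 methyl eugenol (4-allyl-1,2-dimethoxybenzene)
Product: 2 (E)-methylisoeugenol (1,2-dimethoxy-4-[(E)-prop-1-en-1-yl]benzene)
Conditions: [CpRu(κ2-P,N)(MeCN)]PF6 (P,N = 2-(di-isopropylphosphino)-4-tert-butyl-1-methylimidazole; 0.5 mol%), acetone, 25 °C; filtration through silica, distillation
Reagents that add atoms: none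
Why: Catalytic one-position alkene isomerisation (allylarene to 1-propenylarene); conjugation with the arene makes the shift downhill, and this bifunctional ruthenium catalyst is known to give (E)-1-propenylarenes with very high geometric purity under kinetic control. No stereocentre is formed and the aryl ethers are inert.

Step 2
Reactants: 2 (E)-methylisoeugenol (two molecules)
Product: 6 (1R,2S)-1-(3,4-dimethoxyphenyl)-6,7-dimethoxy-2,3-dimethyl-1,2-dihydronaphthalene, via monomer radical cation 3 (not isolated), via open-chain distonic radical cation 4 (not isolated), via aryltetralinyl radical 5 (not isolated)
Conditions: [9-mesityl-3,6-di-tert-butyl-10-phenylacridinium][IDPi] (2 mol%, the anion enantiomer that delivers (1R,2S)-6), Co(dmgBF2)2(MeCN)2 (5 mol%), CH2Cl2 (0.05 M), −40 °C, 450 nm LED, Ar; stop at ca. 75% conversion and recover 2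
Reagents that add atoms: none
Why: Proposed new method: an enantioselective, acceptorless dehydrogenative radical-cation (4+2) homodimerisation under chiral-counteranion control; the closest known reaction types are the chiral-anion-directed photoredox [2+2] cycloaddition of anethole-type styrene radical cations and the acridinium/cobaloxime dehydrogenative annulation of styrene radical cations, whose elementary steps are combined here. The excited acridinium oxidises 2 to radical cation 3, which in CH2Cl2 can pair only with the confined imidodiphosphorimidate anion; attack of the β-carbon of a second molecule of 2 on the β-carbon of 3 in the stacked anti (like) topology forms the C2–C3 bond and gives the C2-symmetric distonic radical cation 4, so that the anion-shielded face of 3 fixes C2 (S in 6), while the configuration at C3 is irrelevant because it is erased later. Ring B then closes by a six-membered intramolecular Friedel–Crafts alkylation in which the benzylic cation carbon C1 attacks C8a of the other veratryl ring, the position para to the C6 methoxy group, through a chair-like transition state with ring C and both methyl groups pseudo-equatorial, which sets C1 (R) trans to the C2 methyl under substrate control; ring A is dearomatised for the lifetime of the arenium ion and rearomatises by proton loss to radical 5. Cobalt(II) removes the hydrogen atom from C3, the only β-C–H of 5, so the alkene can form only at C3=C4; the cobalt(III) hydride releases H2 with the proton and the acridinyl radical returns cobalt to Co(II), so neither a terminal oxidant nor an achiral anion enters the flask. The step needs (4+2) over [2+2] selectivity, which the 3,4-dimethoxy pattern should secure by activating C8a (anethole-type substrates lack this activation and typically stop at the cyclobutane) together with the irreversible loss of H2, while any cyclobutane is re-oxidised and reopened to 4. It needs attack at C8a rather than at the position between side chain and methoxy group, which para activation and sterics should secure; and because both termini of 4 are equivalent, either mode of cyclisation gives the same enantiomer, leaving the ion-paired C–C bond formation as the single enantio-determining event. The reaction is stopped at partial conversion because 6 should be about as easily oxidised as 2.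

## Compound list

1 | methyl eugenol (4-allyl-1,2-dimethoxybenzene) | COc1ccc(CC=C)cc1OC | starting material
2 | (E)-methylisoeugenol (1,2-dimethoxy-4-[(E)-prop-1-en-1-yl]benzene) | COc1ccc(/C=C/C)cc1OC | intermediate
3 | radical cation of 2, ion-paired with the chiral anion (drawn as benzylic cation / β-radical) | COc1ccc([CH+][CH]C)cc1OC | intermediate
4 | (2S,3S)-1,4-bis(3,4-dimethoxyphenyl)-2,3-dimethylbutane-1,4-diyl radical cation (like-configured, C2-symmetric; drawn with C1 cationic and C4 radical) | COc1ccc([CH+][C@H](C)[C@@H](C)[CH]c2ccc(OC)c(OC)c2)cc1OC | intermediate
5 | 1-(3,4-dimethoxyphenyl)-6,7-dimethoxy-2,3-dimethyltetralin-4-yl radical, 1,2-trans-2,3-trans (target numbering; C1 R, C2 R, C3 S; the C2 descriptor differs from that in 6 only through CIP ranking) | COc1ccc([C@@H]2c3cc(OC)c(OC)cc3[CH][C@H](C)[C@H]2C)cc1OC | intermediate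
6 | (1R,2S)-1-(3,4-dimethoxyphenyl)-6,7-dimethoxy-2,3-dimethyl-1,2-dihydronaphthalene | COc1ccc([C@@H]2c3cc(OC)c(OC)cc3C=C(C)[C@H]2C)cc1OC | target

## Step count and risk

Total step count: 2. Longest linear sequence: 2.

The route has only two steps, so both are assessed; step 2, which carries the label, comes first.

**Step 2 (key step).** Four processes are most likely to go wrong.
- Enantioinduction may erode. This can happen through loosening of the ion pair, through competing unlike coupling (whose two modes of ring closure lead to opposite enantiomers), or through a racemic background dimerisation.
- The liberated imidodiphosphorimidic acid may trigger cationic (non-oxidative) dimerisation of 2 towards indane-type dimers.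
- Part of the material may be diverted into the [2+2] manifold if ring closure onto C8a is slower than expected at low temperature.
- The product may be over-oxidised: further electron, proton and hydrogen loss from C2 and C1 would aromatise ring B and erase both stereocentres.

The fallback uses known chemistry and changes the source of enantiopurity from asymmetric catalysis to resolution. It sets out from 2. The oxidative (4+2) dehydrodimerisation is run racemic under achiral conditions (9-mesityl-10-methylacridinium perchlorate, Co(dmgH)2(py)Cl, MeCN, blue LED, room temperature), a reaction type with precedent for electron-rich styrene radical cations. This should give 6 together with its mirror image, (1S,2R)-1-(3,4-dimethoxyphenyl)-6,7-dimethoxy-2,3-dimethyl-1,2-dihydronaphthalene F1. The two are separated by preparative supercritical-fluid chromatography on a polysaccharide carbamate chiral stationary phase, and the absolute configuration is assigned by chiroptical comparison. The fallback comes back to the route at 6.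

**Step 1.** The most likely failure is incomplete geometric control, leaving residual Z alkene. A second is deactivation of the low-loading ruthenium catalyst by phenolic or peroxidic impurities in technical 1. A Z-contaminated monomer would add a second, differently shaped radical-cation ion pair to the key step. The fallback separates the positional shift from the geometric control and sets out from 1. The double bond is moved into conjugation with KOH in hot ethanol, which should give an E-rich mixture that also contains (Z)-methylisoeugenol F2. The whole mixture is then equilibrated to the thermodynamically favoured E isomer with catalytic iodine under visible light (reversible iodine-atom addition) and distilled. The fallback comes back to the route at 2.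

## Further compounds

F1 | step 2 | (1S,2R)-1-(3,4-dimethoxyphenyl)-6,7-dimethoxy-2,3-dimethyl-1,2-dihydronaphthalene | COc1ccc([C@H]2c3cc(OC)c(OC)cc3C=C(C)[C@@H]2C)cc1OC
F2 | step 1 | (Z)-methylisoeugenol (1,2-dimethoxy-4-[(Z)-prop-1-en-1-yl]benzene) | COc1ccc(/C=C\C)cc1OC
A1 | alternative 1 | (2R,3R)-1,4-bis(3,4-dimethoxyphenyl)-2,3-dimethylbutane-1,4-dione | COc1ccc(C(=O)[C@H](C)[C@@H](C)C(=O)c2ccc(OC)c(OC)c2)cc1OC
A2 | alternative 1 | (2R,3R)-1,4-bis(3,4-dimethoxyphenyl)-2,3-dimethylbutane-1,4-diol (carbinol configuration at C1 and C4 not controlled) | COc1ccc(C(O)[C@H](C)[C@@H](C)C(O)c2ccc(OC)c(OC)c2)cc1OC
A3 | alternative 2 | 2,6-di-tert-butyl-4-methoxyphenyl 6,7-dimethoxy-3-methylnaphthalene-2-carboxylate | COc1cc2cc(C)c(C(=O)Oc3c(C(C)(C)C)cc(OC)cc3C(C)(C)C)cc2cc1OC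
A4 | alternative 2 | 2,6-di-tert-butyl-4-methoxyphenyl (1R,2S)-1-(3,4-dimethoxyphenyl)-6,7-dimethoxy-3-methyl-1,2-dihydronaphthalene-2-carboxylate | COc1ccc([C@@H]2c3cc(OC)c(OC)cc3C=C(C)[C@H]2C(=O)Oc2c(C(C)(C)C)cc(OC)cc2C(C)(C)C)cc1OC
A5 | alternative 3 | (1E,3Z)-1,4-bis(3,4-dimethoxyphenyl)-2,3-dimethylbuta-1,3-diene | COc1ccc(/C=C(\C)/C(C)=C\c2ccc(OC)c(OC)c2)cc1OC
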